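A small charge of scavenger, 0.23 equiv, went into Saturday's run, a larger one, 0.58 equiv, into Sunday's, and 0.41 equiv into Tuesday's, with substrate and partner charged alike in each.

all flasks: substrate 0.10 M

| run | partner | scavenger | remark | time |
|---|---|---|---|---|
| Saturday's | 1.5 equiv | 0.23 equiv | run made earlier |  |
| Tuesday's | 1.5 equiv | 0.41 equiv | run made earlier |  |
| Sunday's | 1.5 equiv | 0.58 equiv | run made earlier |  |
| delta | 1.50 equiv | 0.300 equiv |  | 10 min |
| gamma | 1.50 equiv | 0.600 equiv |  | 10 min |

| run | time / min | substrate / % | target / % |
|---|---|---|---|
| Saturday's | 0.833 | 84.7 | 2.0 |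
| Saturday's | 1.50 | 77.3 | 2.8 |
| Saturday's | 3.00 | 67.6 | 8.4 |
| Saturday's | 5.00 | 59.2 | 12.7 |
| Saturday's | 10.0 | 44.4 | 23.6 |
| Tuesday's | 0.833 | 84.6 | 1.1 |
| Tuesday's | 1.50 | 77.1 | 2.7 |
| Tuesday's | 3.00 | 67.8 | 8.0 |
| Tuesday's | 5.00 | 60.3 | 13.2 |
| Tuesday's | 10.0 | 45.6 | 23.5 |
| Sunday's | 0.833 | 84.7 | 1.5 |
| Sunday's | 2.50 | 71.1 | 6.0 |
| Sunday's | 5.00 | 60.3 | 14.0 |
| Sunday's | 8.00 | 50.9 | 20.0 |
| Sunday's | 10.0 | 45.1 | 23.5 |

(scatter of a reading: 0.5 percentage points)

- the numbers in the tables scatter with a standard deviation of 0.5 percentage points
- a reading or a percentage of target counts all its forms, free or not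

- part of the substrate that has reacted at the end, delta
- part of the substrate that has reacted at the end, gamma
- what raising the equivalents of scavenger from its lowest to its highest value here does to the part of the substrate that has reacted (changes below 5 percentage points count as none) (it falls / it rises / no change)

**Does the scavenger move the substrate in these runs?** Not that I can read. At 10.0 min substrate stands at 44.4% on Saturday, 45.6% on Tuesday and 45.1% on Sunday, with no steady direction as scavenger rises and a scatter of 0.5 percentage points. Their mean is 45.0%.

**Then which concentration should be watched?** I would watch [partner], though this is my assumption, since each run holds 1.5 equiv. I take the loss of substrate as first order in substrate and in partner, with [partner] as charged at 0.150 M. That gives 0.00886 L mol⁻¹ s⁻¹. This partner constant, the logarithm of substrate charged over substrate left, divided by the time and by [partner] as charged, turns a partner charge into substrate left.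

**Is it truly a constant?** No. Saturday's logarithm per minute is 0.199 min⁻¹ over the first 0.833 min but 0.0812 min⁻¹ across 10.0 min, so the loss slows. It is no pseudo-first-order constant, just an average, and I use it at 10 min, where it was read.

**Your answer?** Delta and gamma keep 1.50 equiv and 10 min, with 0.300 equiv inside the tried range and 0.600 equiv just above it. I commit to 55.0% reacted in each.

The forecast gives 55% for delta, 55% for gamma and no change, holding that “scavenger has no visible effect on rate or on the lag in target formation”.

Delta reaches 55.5% and gamma 54.8%, so the trend is no change, a shift of −0.7 points.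

    substrate + released group ⇌ idle adduct, settled at all times (K = 11.0 L mol⁻¹)
    intermediate → side product (k = 0.00313 s⁻¹)
    intermediate ⇌ target + released group (K = 0.293 M, k = 0.00333 s⁻¹)
    substrate + partner ⇌ intermediate (K = 2.80 L mol⁻¹, k = 0.0296 L mol⁻¹ s⁻¹)
    crystals ⇌ target, rate k5*(cs5 - [target]) while solid is left; crystals form when [target] > cs5 (solubility = 23.0 mM, k = 0.0229 s⁻¹)
    scavenger + released group → scavenged by-product (k = 0.529 L mol⁻¹ s⁻¹)

The scavenger does leave a mark: at 10.0 min idle adduct is 1.89% in delta and 0.705% in gamma, against a margin of 5 points. Gamma's partner stands at 64% of its charge, and the partner constant gives 55.0% reacted against its 54.8%. Moved singly by one factor, the settings shift gamma's answer in this order: partner (9.3 points), then substrate (6.7 points), then time (6.5 points), then scavenger (0.18 points). For the neighbour, gamma with 0.900 equiv of partner, the partner constant gives 62.0% substrate left. That neighbour flask holds 62% substrate at 10.0 min, so 38.0% has reacted, with 16.1% as target.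

The numbers in the tables were generated by integration from invented constants.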